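**Retrosynthetic overview**
- The target is opened at the C11–O bond: a singlet-oxygen ene reaction on the isopropylidene ketone 3α-senecioyloxy-4α-hydroxy-eudesm-7(11)-en-8-one forms the carbinol and moves the alkene to C6=C7.
- That hydroxy ester is opened at both ring A C–O bonds (C3–O ester, C4–OH): a one-step α-face syn-acyloxyhydroxylation of eudesma-3,7(11)-dien-8-one with bis(senecioyl) peroxide.
- The dienone comes from a trans-fused Δ3-en-8-one by aldol condensation with acetone; the Δ3 alkene and the 5α-H come from reductive triflation and triflate reduction of a Δ4-3-keto octalone whose C8 ketone is masked as a ketal.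
- The octalone comes from a Robinson annulation of ethyl vinyl ketone onto racemic 2-methyl-1,4-cyclohexanedione mono-ketal, with C10 set through the (R)-1-phenylethylamine imine.
- Ring order: ring B is the purchased cyclohexanone, ring A is annulated onto it, and all oxygenation is done late.

Assumption: racemic ketone 1 is bought as a catalogue compound (otherwise one methylation of 1,4-cyclohexanedione monoethylene ketal). Positions are given in eudesmane numbering (C1–C15), and α means the face opposite the C10 methyl.

**Step 1**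
Reactants: 1 racemic 7-methyl-1,4-dioxaspiro[4.5]decan-8-one; 2 (R)-1-phenylethylamine; 3 pent-1-en-3-one (ethyl vinyl ketone)
Product: 6 (7R)-7-methyl-7-(3-oxopentyl)-1,4-dioxaspiro[4.5]decan-8-one, via ketimine 4 (not isolated), via Michael-adduct ketimine 5 (not isolated)
Conditions: 2 (1.05 equiv), p-TsOH (1 mol%), toluene, reflux, Dean–Stark; then 3 (1.3 equiv), THF, 40 °C, 72 h; then AcOH/NaOAc/H2O, 20 °C
Reagents that add atoms: water, O
Why: d'Angelo–Pfau deracemising Michael addition, in which the chiral imine reacts through its more substituted secondary enamine and the enone is delivered in a compact aza-ene-like transition state to the face anti to the phenyl group, so the (R)-auxiliary sets the quaternary C10 centre (R, the 10β-methyl series, about 90% ee expected and upgraded by crystallisation downstream) before buffered hydrolysis releases the amine.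

**Step 2**
Reactants: 6
Product: 7 (4aR)-6,6-(ethylenedioxy)-1,4a-dimethyl-4,4a,5,6,7,8-hexahydronaphthalen-2(3H)-one
Conditions: NaOMe (0.3 equiv), MeOH, 60 °C
Reagents that add atoms: none
Why: intramolecular aldol condensation (the ring-closing half of the Robinson annulation) of the ethyl ketone onto the ring carbonyl forms ring A as the conjugated 4-methyl-Δ4-3-ketone, while the quaternary centre cannot epimerise and the ketal is stable to base.

**Step 3**
Reactants: 7
Product: 9 (4aR,8aR)-6,6-(ethylenedioxy)-1,4a-dimethyl-3,4,4a,5,6,7,8,8a-octahydronaphthalen-2-yl trifluoromethanesulfonate, via lithium enolate 8 (not isolated)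
Conditions: Li (2.1 equiv), t-BuOH (1.0 equiv), NH3/THF, −78 °C; NH3 evaporated; then PhNTf2 (1.2 equiv), THF, 0 → 20 °C
Reagents that add atoms: N-phenylbis(trifluoromethanesulfonimide), O=S(=O)(N(c1ccccc1)S(=O)(=O)C(F)(F)F)C(F)(F)F
Why: Birch-type dissolving-metal reduction of the enone protonates C5 axially on the α face anti to the angular methyl, which sets the trans ring fusion (5α-H) and leaves the regiodefined C3=C4 enolate, and O-triflation traps this enolate without equilibration (reductive enolate triflation).

**Step 4**
Reactants: 9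
Product: 11 (4aR,8aR)-5,8a-dimethyl-3,4,4a,7,8,8a-hexahydronaphthalen-2(1H)-one, via alkene ketal 10 (not isolated)
Conditions: Pd(OAc)2 (5 mol%), PPh3 (10 mol%), HCO2H (2 equiv), Et3N (3 equiv), DMF, 60 °C; then 1 M HCl, THF, 20 °C
Reagents that add atoms: water, O
Why: Cacchi-type palladium-catalysed formate reduction of the vinyl triflate (oxidative addition to zerovalent palladium, hydride from formate, reductive elimination) replaces OTf by H with the C3=C4 alkene kept in place, and mild acid hydrolysis of the dioxolane then unmasks the C8 ketone without touching a stereocentre.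

**Step 5**
Reactants: 11; 12 acetone
Product: 15 (4aR,8aR)-5,8a-dimethyl-3-(propan-2-ylidene)-3,4,4a,7,8,8a-hexahydronaphthalen-2(1H)-one (eudesma-3,7(11)-dien-8-one), via lithium aldolate 13 (not isolated), via tertiary mesylate 14 (not isolated)
Conditions: LiN(i-Pr)2 (1.1 equiv), THF, −78 °C; 12 (1.5 equiv), −78 °C; MsCl (1.5 equiv), −78 → 0 °C; DBU (3 equiv), 20 °C
Reagents that add atoms: none
Why: one-pot aldol condensation, in which kinetic deprotonation occurs at C7 (C9 is neopentyl, next to quaternary C10), the enolate adds to acetone, and in situ mesylation followed by E1cB elimination gives the conjugated isopropylidene ketone, the transient C7 centre being destroyed.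

**Step 6**
Reactants: 16 3-methylbut-2-enoyl chloride (senecioyl chloride), two molecules per molecule of product
Product: 17 bis(3-methylbut-2-enoyl) peroxide
Conditions: 30% aq. H2O2 (0.55 equiv relative to 16), NaOH (1.1 equiv), Et2O/H2O, 0 °C; kept and used as a dried CH2Cl2 solution
Reagents that add atoms: hydrogen peroxide, OO; 3-methylbut-2-enoyl chloride, CC(C)=CC(Cl)=O
Why: Schotten–Baumann double acylation, in which hydroperoxide anion is acylated by one molecule of 16 to the peroxy acid anion and this is acylated by a second molecule of 16 on its other oxygen, is the standard diacyl peroxide synthesis, and the β,β-disubstituted acyl group resists conjugate addition of the peroxide nucleophile.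

**Step 7**
Reactants: 15; 17
Product: 19 (3R,4S,5R,10R)-4-hydroxy-8-oxoeudesm-7(11)-en-3-yl 3-methylbut-2-enoate, via dioxolanylium triflate 18 (not isolated)
Conditions: 17 (1.3 equiv), H2O (2 equiv), TfOH (5 mol%), (CF3)2CHOH/CH2Cl2 1:4, −20 → 0 °C
Reagents that add atoms: water, O
Why: Proposed new method: the open-chain diacyl peroxide, activated as an electrophilic acyloxy donor by triflic acid and the hydrogen-bonding solvent, is attacked at a peroxide oxygen by the only electron-rich alkene (C3=C4) from the α face anti to the axial C10 methyl, giving an axial O–C3 bond and positive charge at tertiary C4; the carbonyl oxygen of the ester just delivered closes onto C4 from the same face (a trans-fused five-membered ring is impossible) to give the cis-fused acyloxonium ion 18, and water opens it at the acetal carbon with collapse to the axial C3 ester and the equatorial tertiary C4 hydroxyl, so both C–O bonds and both stereocentres (3R,4S) arise in one operation; the closest known reaction type is the syn-dihydroxylation of alkenes with cyclic malonoyl or phthaloyl peroxides through dioxonium ions, together with Woodward-type acyloxonium hydrolysis, but an acid-activated acyclic unsaturated diacyl peroxide that leaves its own acyl group in the product has not been described.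

**Step 8**
Reactants: 19
Product: 21 (3R,4S,5R,10R)-4,11-dihydroxy-8-oxoeudesm-6-en-3-yl 3-methylbut-2-enoate (CNP0175033.1), via allylic hydroperoxide 20 (not isolated)
Conditions: O2, tetraphenylporphyrin (1 mol%), white LEDs, CH2Cl2, −20 °C; then PPh3 (1.2 equiv), 0 °C
Reagents that add atoms: dioxygen, O=O
Why: Schenck ene reaction of singlet oxygen with an s-cis α,β-unsaturated ketone, whose geminal selectivity puts the new C–O bond on the β-carbon C11 and takes the allylic hydrogen from C6 (the alkyl group geminal to the carbonyl), moving the alkene to C6=C7; the electron-poor senecioate and the product enone react far more slowly, PPh3 reduces hydroperoxide 20 to the tertiary alcohol, and no stereocentre is formed or disturbed.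

**Compound list**
1 | racemic 7-methyl-1,4-dioxaspiro[4.5]decan-8-one | CC1CC2(OCCO2)CCC1=O | starting material
2 | (R)-1-phenylethylamine | C[C@@H](N)c1ccccc1 | starting material
3 | pent-1-en-3-one (ethyl vinyl ketone) | CCC(=O)C=C | starting material
4 | N-[(1R)-1-phenylethyl] ketimine of 1 (C7 epimers equilibrate through the enamine) | CC1CC2(OCCO2)CCC1=N[C@H](C)c1ccccc1 | intermediate
5 | N-[(1R)-1-phenylethyl] ketimine of 6 (Michael adduct, quaternary centre R) | CCC(=O)CC[C@]1(C)CC2(OCCO2)CCC1=N[C@H](C)c1ccccc1 | intermediate
6 | (7R)-7-methyl-7-(3-oxopentyl)-1,4-dioxaspiro[4.5]decan-8-one | CCC(=O)CC[C@]1(C)CC2(OCCO2)CCC1=O | intermediate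
7 | (4aR)-6,6-(ethylenedioxy)-1,4a-dimethyl-4,4a,5,6,7,8-hexahydronaphthalen-2(3H)-one | O=C1CC[C@]2(C)CC3(OCCO3)CCC2=C1C | intermediate
8 | lithium (4aR,8aR)-6,6-(ethylenedioxy)-1,4a-dimethyl-3,4,4a,5,6,7,8,8a-octahydronaphthalen-2-olate (trans-fused) | CC1=C([O-])CC[C@]2(C)CC3(OCCO3)CC[C@@H]12.[Li+] | intermediate
9 | (4aR,8aR)-6,6-(ethylenedioxy)-1,4a-dimethyl-3,4,4a,5,6,7,8,8a-octahydronaphthalen-2-yl trifluoromethanesulfonate | CC1=C(OS(=O)(=O)C(F)(F)F)CC[C@]2(C)CC3(OCCO3)CC[C@@H]12 | intermediate
10 | ethylene ketal of 11 (trans-fused Δ3 alkene, 5α-H, 10β-Me) | CC1=CCC[C@]2(C)CC3(OCCO3)CC[C@@H]12 | intermediate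
11 | (4aR,8aR)-5,8a-dimethyl-3,4,4a,7,8,8a-hexahydronaphthalen-2(1H)-one | CC1=CCC[C@]2(C)CC(=O)CC[C@@H]12 | intermediate
12 | acetone | CC(C)=O | starting material
13 | lithium alkoxide of the C7 acetone aldol adduct of 11 (C7 epimer mixture) | CC1=CCC[C@]2(C)CC(=O)C(C(C)(C)[O-])C[C@@H]12.[Li+] | intermediate
14 | methanesulfonate of the C7 acetone aldol adduct of 11 (C7 epimer mixture) | CC1=CCC[C@]2(C)CC(=O)C(C(C)(C)OS(C)(=O)=O)C[C@@H]12 | intermediate
15 | (4aR,8aR)-5,8a-dimethyl-3-(propan-2-ylidene)-3,4,4a,7,8,8a-hexahydronaphthalen-2(1H)-one (eudesma-3,7(11)-dien-8-one) | CC1=CCC[C@]2(C)CC(=O)C(=C(C)C)C[C@@H]12 | intermediate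
16 | 3-methylbut-2-enoyl chloride | CC(C)=CC(Cl)=O | starting material
17 | bis(3-methylbut-2-enoyl) peroxide | CC(C)=CC(=O)OOC(=O)C=C(C)C | intermediate
18 | 3α,4α-cis-fused 2-(2-methylprop-1-enyl)-1,3-dioxolan-2-ylium triflate on C3/C4 of the eudesm-7(11)-en-8-one core | CC(C)=CC1O[C@@H]2CC[C@]3(C)CC(=O)C(=C(C)C)C[C@H]3[C@]2(C)[O+]=1.[O-]S(=O)(=O)C(F)(F)F | intermediate
19 | (3R,4S,5R,10R)-4-hydroxy-8-oxoeudesm-7(11)-en-3-yl 3-methylbut-2-enoate (3α-ester, 4α-OH) | CC(C)=CC(=O)O[C@@H]1CC[C@]2(C)CC(=O)C(=C(C)C)C[C@H]2[C@]1(C)O | intermediate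
20 | 3α-(3-methylbut-2-enoyloxy)-4α-hydroxy-11-hydroperoxyeudesm-6-en-8-one | CC(C)=CC(=O)O[C@@H]1CC[C@]2(C)CC(=O)C(C(C)(C)OO)=C[C@H]2[C@]1(C)O | intermediate
21 | (3R,4S,5R,10R)-4,11-dihydroxy-8-oxoeudesm-6-en-3-yl 3-methylbut-2-enoate (CNP0175033.1) | CC(C)=CC(=O)O[C@@H]1CC[C@]2(C)CC(=O)C(C(C)(C)O)=C[C@H]2[C@]1(C)O | target

**Step count**
Total steps: 8. Longest linear sequence: 7 (steps 1, 2, 3, 4, 5, 7, 8); step 6 is a one-step side branch.

**Steps most likely to fail, with fallbacks**

Step 7 (the proposed new reaction). The C4 cation may lose a proton to give allylic esters, acid may move the C3=C4 alkene, or the acyloxonium ion may be opened with the wrong regiochemistry or at the remote alkene carbon. The fallback uses known chemistry, sets out from 15 and comes back to the route at 19. Upjohn dihydroxylation of 15 (OsO4 2 mol%, N-methylmorpholine N-oxide, acetone/H2O, 20 °C) attacks the isolated C3=C4 alkene from the α face and gives 3α,4α-dihydroxyeudesm-7(11)-en-8-one F1. Acylation of its only secondary hydroxyl with 16 (pyridine, DMAP, CH2Cl2, 0 °C) then gives 19; the tertiary hydroxyl does not react.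

Step 8. Singlet oxygen may abstract from the isopropylidene methyls instead of C6, or attack the senecioate, and the hydroperoxide may cyclise. The fallback makes the C11 carbinol by a C–C aldol bond instead of the ene reaction; it sets out from 11 and comes back to the route at 21. The lithium enolate of 11 (LiN(i-Pr)2, ZnCl2, THF, −78 °C) adds to 12 to give 7-(2-hydroxypropan-2-yl)-4,10-dimethyl-Δ3-octal-8-one F2. 2-Iodoxybenzoic acid in DMSO at 70 °C dehydrogenates it to the only possible enone (C10 is quaternary), 11-hydroxyeudesma-3,6-dien-8-one F3. OsO4/N-methylmorpholine N-oxide dihydroxylates the isolated C3=C4 alkene from the α face to 3α,4α,11-trihydroxyeudesm-6-en-8-one F4. Acylation of its single secondary hydroxyl with 16 (pyridine, DMAP, 0 °C) gives 21.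

Step 5. The one-pot sequence may suffer retro-aldol cleavage before mesylation, or elimination to the unconjugated isopropenyl isomer. The fallback replaces the aldol by a cross-coupling; it sets out from 11 and comes back to the route at 15. Palladium-catalysed α-alkenylation of the C7 enolate (Pd2(dba)3, P(t-Bu)3, LiN(SiMe3)2, 2-bromopropene, THF, 40 °C) gives 7-(prop-1-en-2-yl)-4,10-dimethyl-Δ3-octal-8-one F5. DBU in CH2Cl2 (or NaOMe/MeOH) then moves the alkene into conjugation to give 15.

**Further compounds**
F1 | step 7 | 3α,4α-dihydroxyeudesm-7(11)-en-8-one | O[C@@H]1CC[C@]2(C)CC(=O)C(=C(C)C)C[C@H]2[C@]1(C)O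
F2 | step 8 | 7-(2-hydroxypropan-2-yl)-4,10-dimethyl-Δ3-octal-8-one (5α-H, 10β-Me, C7 epimer mixture) | CC1=CCC[C@]2(C)CC(=O)C(C(C)(C)O)C[C@@H]12
F3 | step 8 | 11-hydroxyeudesma-3,6-dien-8-one | CC1=CCC[C@]2(C)CC(=O)C(C(C)(C)O)=C[C@@H]12
F4 | step 8 | 3α,4α,11-trihydroxyeudesm-6-en-8-one | O[C@@H]1CC[C@]2(C)CC(=O)C(C(C)(C)O)=C[C@H]2[C@]1(C)O
F5 | step 5 | 7-(prop-1-en-2-yl)-4,10-dimethyl-Δ3-octal-8-one (5α-H, 10β-Me, C7 epimer mixture) | CC1=CCC[C@]2(C)CC(=O)C(C(C)=C)C[C@@H]12
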